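## The problem

Atoms carry the azulene locants of the target throughout, also in acyclic precursors. Ring B is the cyclopentane C1–C2–C3–C3a–C8a. Ring A is the cycloheptenone C3a–C4–C5=C6–C7(=O)–C8–C8a.

- The rings share the C3a–C8a bond, and H-3a and the 8a-methyl are trans.
- Five contiguous stereocentres must be set: the secondary carbinol C1, the tertiary carbinol C3 (isopropyl), the ring-fusion CH C3a, the ester-bearing C4 and the quaternary C8a. The 8a-methyl, 1-OH and 3-OH lie on one face of ring B.
- C4 is the centre that can be set early by a reagent and then used. Through allylic strain it can decide which face of C3a forms a bond, and its acyloxy group can deliver oxygen to C3. C1 and C8a are remote from C4 and need a reagent-controlled step of their own.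
- The aroyl ester sits 1,3 to a tertiary alcohol and is allylic, so acyl migration and elimination threaten under base or acid. The free phenol must be masked until the end, and only a mild unmasking may follow the ring-forming event.
- The enabling feature is that the C3a–C8a bond divides a ten-membered carbocycle. O-1 sits where an epoxide across C1–C8a leaves its oxygen when C8a is attacked. C3 is the tertiary cation left when C3a of a C3=C3a alkene is the nucleophile. The carbonyl oxygen of the O-4 ester can reach that cation through a six-membered dioxanylium ring.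
- The C5=C6 alkene is conjugated to the C7 ketone and is too electron-poor to compete.

## Retrosynthesis

**31 from 30.** Only the phenol O–Si bond is cut. A triisopropylsilyl ether is chosen over the tert-butyldimethylsilyl ether because the electron-poor aryl silyl ether must survive a pH 10 epoxidation, two oxidations, chromium salts and BF3. Buffered fluoride then removes it without touching the ester.

**30 from 28 (through 29).** The C3a–C8a bond and the O–C3 bond are cut, opening both rings to the epoxy cyclodecadienone 28. This removes two rings and the centres C3, C3a and C8a in one operation, where stepwise annulation would need separate solutions for the quaternary carbon and the tertiary carbinol.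

- The forward reaction needs a trans-epoxide of (1R,8aR) configuration, opened at C8a with inversion.
- It needs the C3=C3a alkene with isopropyl cis to C4 (Z). In ring B the new bond is flanked by the former epoxide bond and the former alkene bond, and their twists must have the same sense. Only the ring-trans alkene matches the twist fixed by rear-side opening of this epoxide while C4 stays on the C8 side, which is the trans fusion. The geometric isomer would be channelled to the cis-fused ring system.
- The isopropyl group cis to C4 also gives the 4-stereocentre its grip on the C3a face through allylic 1,3-strain.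

**28 from 27 and 25.** The C6–C7 bond is cut (chromium/nickel-mediated alkenyl iodide–aldehyde coupling, then oxidation). Closing at C4–C5 instead would create the C4 stereocentre during ring closure without control. Closing at C6–C7 creates only a carbinol that is oxidised away, and it delivers the Z-enone from a Z-alkenyl iodide with retention. The precursor 25 is acyclic. The forward step must tolerate ester, epoxide and aryl silyl ether and must overcome the strain of the ten-membered ring.

**25 from 24, 23 and 22.** The epoxide C–O bonds are cut back to the E-alkene of 22, and the aldehyde to a PMB ether. Epoxidising at this stage keeps the epoxide out of every hydride and organometallic step, which an early allylic-alcohol epoxidation would not. The price is site selectivity. This is expected because the other trisubstituted alkene carries an allylic aroyloxy group and a branched substituent, and the third alkene is an iodoalkene.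

**22 from 18 and 21; 21 from 19.** The ester C–O bond is cut. The aroyl group is introduced before the ring is formed, so no protecting group is needed on O-4 and the ester can act later as the internal nucleophile.

**18 from 16; 16 from 13 and 14.** The C6–I bond and the C4–C5 bond are cut. Catalytic asymmetric addition of propyne (14) to enal 13 sets C4. Hydroxyl-directed trans-hydroalumination and iodination then give the Z-alkenyl iodide with iodine cis to C4, the geometry of the ring enone. One building block thus supplies C5, C6 and the 6-methyl.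

**13 from 12, 11 and 9.** The C3–isopropyl bond and the C3–I bond are cut back to the alkyne of 9. Trans-hydroalumination places iodine cis to C4, and cross-coupling with retention puts isopropyl in its place. This fixes the Z geometry that the key step needs. Starting from an isopropyl alkyne and adding the C2 chain by the same sequence would give the opposite geometry.

**9 from 6 and 7; 6 from 5, 2 and 1.** The C2–C3 bond is cut (copper-catalysed alkynyl–allyl coupling with prop-2-yn-1-ol 7). The allylic bromide 6 comes from alcohol 5, and 5 from zirconium-catalysed methylalumination of the PMB ether 2 of but-3-yn-1-ol (1) with a one-carbon electrophile. That step sets the E-alkene that later becomes the trans-epoxide and installs the 8a-methyl.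

## Roads not taken

**Alternative 1: ring B by carbenoid C–H insertion.**

- Cut: the C2–C3 bond.
- Forward step: Rh2(OAc)4 converts the open-chain diazoketone A2 into a carbenoid that inserts into the silyloxy-activated methine C–H, giving cyclopentanone A1 with retention at C3.
- Merits: 1,5-insertion next to oxygen is dependable. C3, C3a and C8a are fixed before ring closure, so the ring-forming step carries less stereochemical risk than a transannular closure.
- Weak points: A2 needs three contiguous stereocentres, one quaternary, built in an open chain. Insertion into the isopropyl methine or the silyl ethyl groups can compete. After A1, all of ring A is still to be made from two ester arms, with the C4 carbinol, the enone and a face-selective reduction of the C1 ketone towards the hindered cis-to-methyl alcohol.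
- Comparison: the key step is safer than the chosen one. The chosen plan sets against this that one step closes both rings and sets three centres, with C4 already in place to direct it.

**Alternative 2: aldol-lactonisation to a bicyclic β-lactone.**

- Cut: the C3–C3a bond and the lactone C–O bond.
- Forward step: keto acid A4, activated with p-TolSO2Cl and a chiral isothiourea, forms an acylammonium enolate that adds to the isopropyl ketone and lactonises to A3.
- Merits: catalytic. O-3 ends up cis to the C4 carbon by the geometry of the four-membered ring, the same relation the dioxanylium ion provides, but without a free cation. The later seven-membered ring closure is easier than a ten-membered one. In these two respects it is better than the chosen plan.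
- Weak points: an isopropyl ketone is a slow aldol acceptor. The catalyst must override or match the C1/C8a centres to place H-3a trans to the 8a-methyl. The C4 stereocentre would arise only in the later ring closure with no obvious control, followed by ketal removal and oxidation-state changes.
- Comparison: the chosen plan has C4 set by a catalyst early and uses it twice, but accepts a harder macrocyclisation.

**Alternative 3: intramolecular Buchner ring expansion.**

- Cut: both bonds from C3a to C4 and to C8a.
- Forward step: Rh2(O2CCF3)4 turns aryl diazoketone A6 into a carbenoid that cyclopropanates the arene; the norcaradiene opens to the dihydroazulenone A5.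
- Merits: by far the shortest entry to the hydroazulene carbon framework, from a simple arene, with the 6-methyl and a C7 oxygen in place. On early step economy it beats the chosen plan.
- Weak points: A5 has only the C1 and C3a stereocentres. The quaternary methyl at C8a, the isopropyl carbinol at C3, the C4 oxygen and the trans fusion would all have to be added to a mobile cycloheptatriene by substrate control. The two ortho positions can both react, and hydrogen shifts in the triene are easy.
- Comparison: the chosen plan spends sixteen steps before its key step but emerges with every stereocentre and every oxygen of the target.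

Key step: step 17

Assumption: in step 8 the (S,S)-ligand is taken to give the 4R carbinol, by analogy with alkynylations of enals; if the sense proves opposite, the (R,R)-ligand is used with no other change.

## Route

**Step 1**
Reactants: 1 but-3-yn-1-ol
Product: 2 1-[(but-3-yn-1-yloxy)methyl]-4-methoxybenzene
Conditions: NaH, 4-methoxybenzyl chloride, Bu4NI (cat.), THF/DMF, 0 °C to rt
Reagents that add atoms: 4-methoxybenzyl chloride, COc1ccc(CCl)cc1
Why: Williamson etherification; the alkoxide is alkylated while the far less acidic alkyne C–H is left alone. The PMB ether can later be removed oxidatively in the presence of ester, epoxide and aryl silyl ether.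

**Step 2**
Reactants: 2 1-[(but-3-yn-1-yloxy)methyl]-4-methoxybenzene
Product: 5 (2E)-5-[(4-methoxybenzyl)oxy]-3-methylpent-2-en-1-ol, via alkenyldimethylalane 3 (not isolated), via lithium butyl(alkenyl)dimethylalanate 4 (not isolated)
Conditions: AlMe3, Cp2ZrCl2 (20 mol %), CH2Cl2, 0 °C to rt; then n-BuLi, THF/hexane, −78 °C; (CH2O)n, −78 °C to rt
Reagents that add atoms: trimethylaluminium, C[Al](C)C; paraformaldehyde (as formaldehyde), C=O
Why: Negishi zirconium-catalysed methylalumination adds methyl and aluminium syn, with aluminium on the terminal carbon, which fixes the E-alkene (C1=C8a) and the 8a-methyl. The butyl ate complex transfers the alkenyl group to formaldehyde with retention and gives the allylic alcohol (C2).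

**Step 3**
Reactants: 5 (2E)-5-[(4-methoxybenzyl)oxy]-3-methylpent-2-en-1-ol
Product: 6 1-({[(3E)-5-bromo-3-methylpent-3-en-1-yl]oxy}methyl)-4-methoxybenzene
Conditions: CBr4, PPh3, CH2Cl2, 0 °C
Reagents that add atoms: carbon tetrabromide, BrC(Br)(Br)Br
Why: Appel bromination of a primary allylic alcohol under neutral conditions; the alkene geometry and the PMB ether are not touched. The bromide is used at once.

**Step 4**
Reactants: 6 1-({[(3E)-5-bromo-3-methylpent-3-en-1-yl]oxy}methyl)-4-methoxybenzene; 7 prop-2-yn-1-ol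
Product: 9 (5E)-8-[(4-methoxybenzyl)oxy]-6-methyloct-5-en-2-yn-1-ol, via (3-hydroxyprop-1-ynyl)copper 8 (not isolated)
Conditions: CuI (10 mol %), Bu4NCl, K2CO3, DMF, rt
Reagents that add atoms: none
Why: Copper-catalysed alkynyl–allyl coupling; the monovalent copper acetylide displaces the primary allylic bromide at the unhindered carbon (the other allyl terminus is fully substituted). This gives the 1,4-enyne (C2–C3 bond) with the E-alkene intact and the free hydroxyl tolerated.

**Step 5**
Reactants: 9 (5E)-8-[(4-methoxybenzyl)oxy]-6-methyloct-5-en-2-yn-1-ol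
Product: 11 (2Z,5E)-3-iodo-8-[(4-methoxybenzyl)oxy]-6-methylocta-2,5-dien-1-ol, via cyclic sodium alkenylalanate 10 (not isolated)
Conditions: NaAlH2(OCH2CH2OMe)2 (Red-Al), THF, 0 °C to rt; then EtOAc; I2, THF, −78 to 0 °C
Reagents that add atoms: iodine, II
Why: Hydroxyl-directed trans-hydroalumination of a propargylic alcohol; hydride goes to C3a and aluminium to C3 inside a five-membered ring. Iodinolysis therefore puts iodine on C3 cis to C4 (the Corey trisubstituted-alkene protocol).

**Step 6**
Reactants: 11 (2Z,5E)-3-iodo-8-[(4-methoxybenzyl)oxy]-6-methylocta-2,5-dien-1-ol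
Product: 12 (2Z,5E)-8-[(4-methoxybenzyl)oxy]-6-methyl-3-(propan-2-yl)octa-2,5-dien-1-ol
Conditions: i-PrZnBr (3 equiv), PdCl2(dppf) (5 mol %), THF, rt to 40 °C
Reagents that add atoms: isopropylzinc bromide, CC(C)[Zn]Br
Why: Negishi coupling with retention at the alkenyl carbon, so isopropyl takes the place of iodine cis to C4, the Z geometry the ring closure needs. The wide bite angle of dppf makes reductive elimination faster than isomerisation of the secondary alkyl group.

**Step 7**
Reactants: 12 (2Z,5E)-8-[(4-methoxybenzyl)oxy]-6-methyl-3-(propan-2-yl)octa-2,5-dien-1-ol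
Product: 13 (2Z,5E)-8-[(4-methoxybenzyl)oxy]-6-methyl-3-(propan-2-yl)octa-2,5-dienal
Conditions: MnO2, CH2Cl2, rt
Reagents that add atoms: none
Why: Selective allylic oxidation on a neutral surface; Z-enals of this type (as in nerol to neral) survive without isomerisation, and the PMB ether is inert.

**Step 8**
Reactants: 13 (2Z,5E)-8-[(4-methoxybenzyl)oxy]-6-methyl-3-(propan-2-yl)octa-2,5-dienal; 14 propyne
Product: 16 (4R,5Z,8E)-11-[(4-methoxybenzyl)oxy]-9-methyl-6-(propan-2-yl)undeca-5,8-dien-2-yn-4-ol, via methyl(prop-1-ynyl)zinc 15 (not isolated)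
Conditions: Me2Zn, (S,S)-ProPhenol (20 mol %), Ph3P=O (40 mol %), toluene, 0 to 4 °C
Reagents that add atoms: none
Why: Catalytic asymmetric alkynylation of an enal by a dinuclear zinc–ProPhenol complex; the alkynylzinc adds 1,2 to the aldehyde held in the chiral pocket and sets C4. The centre is 4R here and becomes 4S in the target only through a change of substituent priorities.

**Step 9**
Reactants: 16 (4R,5Z,8E)-11-[(4-methoxybenzyl)oxy]-9-methyl-6-(propan-2-yl)undeca-5,8-dien-2-yn-4-ol
Product: 18 (2Z,4R,5Z,8E)-2-iodo-11-[(4-methoxybenzyl)oxy]-9-methyl-6-(propan-2-yl)undeca-2,5,8-trien-4-ol, via cyclic sodium alkenylalanate 17 (not isolated)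
Conditions: NaAlH2(OCH2CH2OMe)2 (Red-Al), THF, 0 °C to rt; then EtOAc; I2, THF, −78 to 0 °C
Reagents that add atoms: iodine, II
Why: Second directed trans-hydroalumination and iodination; hydride goes to C5 and iodine to C6 cis to C4, the geometry of the future ring enone. The isolated alkenes are not reduced and C4 is untouched.

**Step 10**
Reactants: 19 4-hydroxybenzoic acid
Product: 21 4-{[tri(propan-2-yl)silyl]oxy}benzoic acid, via silyl ester silyl ether 20 (not isolated)
Conditions: chlorotri(propan-2-yl)silane (2.2 equiv), imidazole, DMF, rt; then AcOH/THF/H2O, rt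
Reagents that add atoms: chlorotri(propan-2-yl)silane, CC(C)[Si](Cl)(C(C)C)C(C)C
Why: Both hydroxyls are silylated and the labile silyl ester is hydrolysed selectively, leaving the aryl silyl ether.

**Step 11**
Reactants: 18 (2Z,4R,5Z,8E)-2-iodo-11-[(4-methoxybenzyl)oxy]-9-methyl-6-(propan-2-yl)undeca-2,5,8-trien-4-ol; 21 4-{[tri(propan-2-yl)silyl]oxy}benzoic acid
Product: 22 (2Z,4R,5Z,8E)-2-iodo-11-[(4-methoxybenzyl)oxy]-9-methyl-6-(propan-2-yl)undeca-2,5,8-trien-4-yl 4-{[tri(propan-2-yl)silyl]oxy}benzoate
Conditions: DCC, DMAP (cat.), CH2Cl2, 0 °C to rt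
Reagents that add atoms: none
Why: Steglich esterification; the C4–O bond is not broken, so configuration is retained and no allylic transposition can occur.

**Step 12**
Reactants: 22 (2Z,4R,5Z,8E)-2-iodo-11-[(4-methoxybenzyl)oxy]-9-methyl-6-(propan-2-yl)undeca-2,5,8-trien-4-yl 4-{[tri(propan-2-yl)silyl]oxy}benzoate
Product: 23 (2Z,4R,5Z)-2-iodo-7-[(2R,3R)-3-{2-[(4-methoxybenzyl)oxy]ethyl}-3-methyloxiran-2-yl]-6-(propan-2-yl)hepta-2,5-dien-4-yl 4-{[tri(propan-2-yl)silyl]oxy}benzoate
Conditions: D-fructose-derived Shi ketone (30 mol %), KHSO5 (as 2KHSO5·KHSO4·K2SO4), K2CO3, Bu4NHSO4 (cat.), MeCN/CH2(OMe)2, aq. Na2B4O7 buffer, 0 °C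
Reagents that add atoms: potassium peroxymonosulfate, [K+].[O-]S(=O)(=O)OO
Why: Shi epoxidation; the chiral dioxirane attacks the electron-rich, unhindered E-trisubstituted alkene through a spiro transition state and should give the (R,R)-epoxide (C1 R, C8a R) under reagent control. The C3=C3a alkene is deactivated by the allylic aroyloxy group and shielded by isopropyl, and the iodoalkene is electron-poor.

**Step 13**
Reactants: 23 (2Z,4R,5Z)-2-iodo-7-[(2R,3R)-3-{2-[(4-methoxybenzyl)oxy]ethyl}-3-methyloxiran-2-yl]-6-(propan-2-yl)hepta-2,5-dien-4-yl 4-{[tri(propan-2-yl)silyl]oxy}benzoate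
Product: 24 (2Z,4R,5Z)-7-[(2R,3R)-3-(2-hydroxyethyl)-3-methyloxiran-2-yl]-2-iodo-6-(propan-2-yl)hepta-2,5-dien-4-yl 4-{[tri(propan-2-yl)silyl]oxy}benzoate
Conditions: DDQ, CH2Cl2/pH 7 buffer (NaH2PO4/Na2HPO4), 0 °C to rt
Reagents that add atoms: none
Why: Oxidative cleavage of the PMB ether through the benzylic oxocarbenium ion; the buffer protects the epoxide, and ester, aryl silyl ether and iodoalkene are inert to DDQ.

**Step 14**
Reactants: 24 (2Z,4R,5Z)-7-[(2R,3R)-3-(2-hydroxyethyl)-3-methyloxiran-2-yl]-2-iodo-6-(propan-2-yl)hepta-2,5-dien-4-yl 4-{[tri(propan-2-yl)silyl]oxy}benzoate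
Product: 25 (2Z,4R,5Z)-2-iodo-7-[(2R,3R)-3-methyl-3-(2-oxoethyl)oxiran-2-yl]-6-(propan-2-yl)hepta-2,5-dien-4-yl 4-{[tri(propan-2-yl)silyl]oxy}benzoate
Conditions: Dess–Martin periodinane, NaHCO3, CH2Cl2, 0 °C; used without chromatography
Reagents that add atoms: none
Why: Dess–Martin oxidation under buffered, non-basic conditions gives the β,γ-epoxy aldehyde (C7) without β-elimination; it is carried forward directly.

**Step 15**
Reactants: 25 (2Z,4R,5Z)-2-iodo-7-[(2R,3R)-3-methyl-3-(2-oxoethyl)oxiran-2-yl]-6-(propan-2-yl)hepta-2,5-dien-4-yl 4-{[tri(propan-2-yl)silyl]oxy}benzoate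
Product: 27 (1R,3Z,5R,6Z,10R)-8-hydroxy-7,10-dimethyl-3-(propan-2-yl)-11-oxabicyclo[8.1.0]undeca-3,6-dien-5-yl 4-{[tri(propan-2-yl)silyl]oxy}benzoate (both C-8 epimers), via alkenylchromium dichloride 26 (not isolated)
Conditions: CrCl2 (10 equiv), NiCl2 (10 mol %), DMSO/THF, rt, 2 mM, slow addition of 25
Reagents that add atoms: none
Why: Nozaki–Hiyama–Kishi macrocyclisation; zerovalent nickel inserts into the C6–I bond, the alkenyl group passes to trivalent chromium and adds to the aldehyde only, with retention of the Z geometry. Ester, epoxide and aryl silyl ether are tolerated, and the new carbinol centre does not matter because it is oxidised next.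

**Step 16**
Reactants: 27 (1R,3Z,5R,6Z,10R)-8-hydroxy-7,10-dimethyl-3-(propan-2-yl)-11-oxabicyclo[8.1.0]undeca-3,6-dien-5-yl 4-{[tri(propan-2-yl)silyl]oxy}benzoate
Product: 28 (1R,3Z,5R,6Z,10R)-7,10-dimethyl-8-oxo-3-(propan-2-yl)-11-oxabicyclo[8.1.0]undeca-3,6-dien-5-yl 4-{[tri(propan-2-yl)silyl]oxy}benzoate
Conditions: Dess–Martin periodinane, NaHCO3, CH2Cl2, 0 °C to rt
Reagents that add atoms: none
Why: Dess–Martin oxidation of the allylic alcohol; both epimers converge on the enone, which makes the C5=C6 alkene electron-poor for the next step.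

**Step 17**
Reactants: 28 (1R,3Z,5R,6Z,10R)-7,10-dimethyl-8-oxo-3-(propan-2-yl)-11-oxabicyclo[8.1.0]undeca-3,6-dien-5-yl 4-{[tri(propan-2-yl)silyl]oxy}benzoate
Product: 30 (1R,3R,3aS,4S,8aR)-1,3-dihydroxy-6,8a-dimethyl-7-oxo-3-(propan-2-yl)-1,2,3,3a,4,7,8,8a-octahydroazulen-4-yl 4-{[tri(propan-2-yl)silyl]oxy}benzoate, via zwitterionic dioxanylium trifluoroborate 29 (not isolated)
Conditions: BF3·OEt2 (1.2 equiv), CH2Cl2, −78 to −40 °C; then THF/H2O, NaHCO3, −40 °C to rt
Reagents that add atoms: water, O
Why: BF3 binds the epoxide oxygen and the C8a–O bond breaks at the tertiary carbon as C3a of the Z-alkene attacks its rear side across the ring, forming the C3a–C8a bond with inversion at C8a and leaving a tertiary cation at C3. The closest known reaction type is the Lewis-acid transannular cyclisation of germacrene-type epoxides, here terminated by neighbouring-group capture as in acyloxonium chemistry. Ring A (seven-membered) closes in the exo mode with respect to both alkene and epoxide, and ring B (five-membered) in the formally endo mode with respect to both, which is feasible only because the medium ring already holds C3a and C8a within bonding distance. C8a and C1 take their configuration from the trans-epoxide (inversion at C8a, retention at C1, hence 8a-methyl cis to 1-OH). C3a is set by the alkene face that meets C8a: with isopropyl cis to C4, allylic 1,3-strain holds H-4 in the alkene plane, C5 and the ring chain on one face and the aroyloxy group on the other, so C8a arrives on the C5 face and gives 3aS; this is the trans fusion, because the twist about C3–C3a imposed by the ring-trans alkene matches the twist about C1–C8a imposed by rear-side opening of the (1R,8aR)-epoxide. C3 is set by the aroyl carbonyl on O-4, which can reach the cation only on the side of the C3a–C4 bond; it closes the six-membered dioxanylium ion 29 with O-3 cis to C4, and water opens this to the orthoacid, which collapses to the less hindered secondary ester and the tertiary alcohol. The step needs C3=C3a to react and C5=C6 not (secured by the enone), opening at C8a and not C1 (tertiary carbon), and capture faster than proton loss or ionisation of the allylic ester (low temperature, electron-rich aroyl carbonyl, enone-deactivated allyl system).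

**Step 18**
Reactants: 30 (1R,3R,3aS,4S,8aR)-1,3-dihydroxy-6,8a-dimethyl-7-oxo-3-(propan-2-yl)-1,2,3,3a,4,7,8,8a-octahydroazulen-4-yl 4-{[tri(propan-2-yl)silyl]oxy}benzoate
Product: 31 (1R,3R,3aS,4S,8aR)-1,3-dihydroxy-6,8a-dimethyl-7-oxo-3-(propan-2-yl)-1,2,3,3a,4,7,8,8a-octahydroazulen-4-yl 4-hydroxybenzoate
Conditions: Bu4NF, AcOH (1:1), THF, 0 °C
Reagents that add atoms: none
Why: Fluoride cleaves the aryl O–Si bond readily because the para-acyl phenoxide is a good leaving group. Acetic acid buffering prevents base-induced acyl migration to O-3 and enone side reactions, and the alcohols are unaffected.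

## Compound list

1 | but-3-yn-1-ol | C#CCCO | starting material
2 | 1-[(but-3-yn-1-yloxy)methyl]-4-methoxybenzene | C#CCCOCc1ccc(OC)cc1 | intermediate
3 | {(1E)-4-[(4-methoxybenzyl)oxy]-2-methylbut-1-en-1-yl}dimethylalane | C[Al](C)/C=C(\C)CCOCc1ccc(OC)cc1 | intermediate (not isolated)
4 | lithium butyl{(1E)-4-[(4-methoxybenzyl)oxy]-2-methylbut-1-en-1-yl}dimethylalanate | [Li+].CCCC[Al-](C)(C)/C=C(\C)CCOCc1ccc(OC)cc1 | intermediate (not isolated)
5 | (2E)-5-[(4-methoxybenzyl)oxy]-3-methylpent-2-en-1-ol | OC/C=C(\C)CCOCc1ccc(OC)cc1 | intermediate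
6 | 1-({[(3E)-5-bromo-3-methylpent-3-en-1-yl]oxy}methyl)-4-methoxybenzene | BrC/C=C(\C)CCOCc1ccc(OC)cc1 | intermediate
7 | prop-2-yn-1-ol | C#CCO | starting material
8 | (3-hydroxyprop-1-yn-1-yl)copper (monovalent copper acetylide of 7) | OCC#C[Cu] | intermediate (not isolated)
9 | (5E)-8-[(4-methoxybenzyl)oxy]-6-methyloct-5-en-2-yn-1-ol | OCC#CC/C=C(\C)CCOCc1ccc(OC)cc1 | intermediate
10 | sodium 2,2-bis(2-methoxyethoxy)-3-{(2E)-5-[(4-methoxybenzyl)oxy]-3-methylpent-2-en-1-yl}-2,5-dihydro-1,2-oxaluminol-2-uide | [Na+].COCCO[Al-]1(OCCOC)OCC=C1C/C=C(\C)CCOCc2ccc(OC)cc2 | intermediate (not isolated)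
11 | (2Z,5E)-3-iodo-8-[(4-methoxybenzyl)oxy]-6-methylocta-2,5-dien-1-ol | OC/C=C(\I)C/C=C(\C)CCOCc1ccc(OC)cc1 | intermediate
12 | (2Z,5E)-8-[(4-methoxybenzyl)oxy]-6-methyl-3-(propan-2-yl)octa-2,5-dien-1-ol | OC/C=C(\C(C)C)C/C=C(\C)CCOCc1ccc(OC)cc1 | intermediate
13 | (2Z,5E)-8-[(4-methoxybenzyl)oxy]-6-methyl-3-(propan-2-yl)octa-2,5-dienal | O=C/C=C(\C(C)C)C/C=C(\C)CCOCc1ccc(OC)cc1 | intermediate
14 | propyne | CC#C | starting material
15 | methyl(prop-1-yn-1-yl)zinc | C[Zn]C#CC | intermediate (not isolated)
16 | (4R,5Z,8E)-11-[(4-methoxybenzyl)oxy]-9-methyl-6-(propan-2-yl)undeca-5,8-dien-2-yn-4-ol | CC#C[C@H](O)/C=C(\C(C)C)C/C=C(\C)CCOCc1ccc(OC)cc1 | intermediate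
17 | sodium (5R)-2,2-bis(2-methoxyethoxy)-3-methyl-5-[(1Z,4E)-7-[(4-methoxybenzyl)oxy]-5-methyl-2-(propan-2-yl)hepta-1,4-dien-1-yl]-2,5-dihydro-1,2-oxaluminol-2-uide | [Na+].CC1=C[C@@H](/C=C(\C(C)C)C/C=C(\C)CCOCc2ccc(OC)cc2)O[Al-]1(OCCOC)OCCOC | intermediate (not isolated)
18 | (2Z,4R,5Z,8E)-2-iodo-11-[(4-methoxybenzyl)oxy]-9-methyl-6-(propan-2-yl)undeca-2,5,8-trien-4-ol | C/C(I)=C/[C@H](O)/C=C(\C(C)C)C/C=C(\C)CCOCc1ccc(OC)cc1 | intermediate
19 | 4-hydroxybenzoic acid | OC(=O)c1ccc(O)cc1 | starting material
20 | tri(propan-2-yl)silyl 4-{[tri(propan-2-yl)silyl]oxy}benzoate | CC(C)[Si](OC(=O)c1ccc(O[Si](C(C)C)(C(C)C)C(C)C)cc1)(C(C)C)C(C)C | intermediate (not isolated)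
21 | 4-{[tri(propan-2-yl)silyl]oxy}benzoic acid | OC(=O)c1ccc(O[Si](C(C)C)(C(C)C)C(C)C)cc1 | intermediate
22 | (2Z,4R,5Z,8E)-2-iodo-11-[(4-methoxybenzyl)oxy]-9-methyl-6-(propan-2-yl)undeca-2,5,8-trien-4-yl 4-{[tri(propan-2-yl)silyl]oxy}benzoate | C/C(I)=C/[C@H](OC(=O)c1ccc(O[Si](C(C)C)(C(C)C)C(C)C)cc1)/C=C(\C(C)C)C/C=C(\C)CCOCc2ccc(OC)cc2 | intermediate
23 | (2Z,4R,5Z)-2-iodo-7-[(2R,3R)-3-{2-[(4-methoxybenzyl)oxy]ethyl}-3-methyloxiran-2-yl]-6-(propan-2-yl)hepta-2,5-dien-4-yl 4-{[tri(propan-2-yl)silyl]oxy}benzoate | C/C(I)=C/[C@H](OC(=O)c1ccc(O[Si](C(C)C)(C(C)C)C(C)C)cc1)/C=C(\C(C)C)C[C@H]3O[C@]3(C)CCOCc2ccc(OC)cc2 | intermediate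
24 | (2Z,4R,5Z)-7-[(2R,3R)-3-(2-hydroxyethyl)-3-methyloxiran-2-yl]-2-iodo-6-(propan-2-yl)hepta-2,5-dien-4-yl 4-{[tri(propan-2-yl)silyl]oxy}benzoate | C/C(I)=C/[C@H](OC(=O)c1ccc(O[Si](C(C)C)(C(C)C)C(C)C)cc1)/C=C(\C(C)C)C[C@H]3O[C@]3(C)CCO | intermediate
25 | (2Z,4R,5Z)-2-iodo-7-[(2R,3R)-3-methyl-3-(2-oxoethyl)oxiran-2-yl]-6-(propan-2-yl)hepta-2,5-dien-4-yl 4-{[tri(propan-2-yl)silyl]oxy}benzoate | C/C(I)=C/[C@H](OC(=O)c1ccc(O[Si](C(C)C)(C(C)C)C(C)C)cc1)/C=C(\C(C)C)C[C@H]3O[C@]3(C)CC=O | intermediate
26 | alkenylchromium dichloride (trivalent chromium) formed from 25 at the iodine-bearing carbon C6 | C/C([Cr](Cl)Cl)=C/[C@H](OC(=O)c1ccc(O[Si](C(C)C)(C(C)C)C(C)C)cc1)/C=C(\C(C)C)C[C@H]3O[C@]3(C)CC=O | intermediate (not isolated)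
27 | (1R,3Z,5R,6Z,10R)-8-hydroxy-7,10-dimethyl-3-(propan-2-yl)-11-oxabicyclo[8.1.0]undeca-3,6-dien-5-yl 4-{[tri(propan-2-yl)silyl]oxy}benzoate (both C-8 epimers) | C/C1=C/[C@H](OC(=O)c2ccc(O[Si](C(C)C)(C(C)C)C(C)C)cc2)/C=C(\C(C)C)C[C@H]3O[C@]3(C)CC1O | intermediate
28 | (1R,3Z,5R,6Z,10R)-7,10-dimethyl-8-oxo-3-(propan-2-yl)-11-oxabicyclo[8.1.0]undeca-3,6-dien-5-yl 4-{[tri(propan-2-yl)silyl]oxy}benzoate | C/C1=C/[C@H](OC(=O)c2ccc(O[Si](C(C)C)(C(C)C)C(C)C)cc2)/C=C(\C(C)C)C[C@H]3O[C@]3(C)CC1=O | intermediate
29 | tricyclic 2-aryl-1,3-dioxan-2-ylium ion bridging O-4 and O-3 of the hydroazulenone, with O-1 bound to BF3 (zwitterion) | CC1=C[C@H](O3)[C@@H]2[C@@](C)(CC1=O)[C@H](O[B-](F)(F)F)C[C@@]2([O+]=C3c4ccc(O[Si](C(C)C)(C(C)C)C(C)C)cc4)C(C)C | intermediate (not isolated)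
30 | (1R,3R,3aS,4S,8aR)-1,3-dihydroxy-6,8a-dimethyl-7-oxo-3-(propan-2-yl)-1,2,3,3a,4,7,8,8a-octahydroazulen-4-yl 4-{[tri(propan-2-yl)silyl]oxy}benzoate | CC1=C[C@H](OC(=O)c2ccc(O[Si](C(C)C)(C(C)C)C(C)C)cc2)[C@@H]2[C@@](C)(CC1=O)[C@H](O)C[C@@]2(O)C(C)C | intermediate
31 | (1R,3R,3aS,4S,8aR)-1,3-dihydroxy-6,8a-dimethyl-7-oxo-3-(propan-2-yl)-1,2,3,3a,4,7,8,8a-octahydroazulen-4-yl 4-hydroxybenzoate | CC1=C[C@H](OC(=O)c2ccc(O)cc2)[C@@H]2[C@@](C)(CC1=O)[C@H](O)C[C@@]2(O)C(C)C | target

## Step count and risks

Total step count: 18. Longest linear sequence: 17 steps (steps 1–9 and 11–18, from but-3-yn-1-ol); step 10 is the one-step side branch.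

**Step 17 (key step).**

- Most likely to go wrong: the ring-B closure is formally endo at both reacting partners, so orbital overlap is poor. Opening of the β,γ-epoxy ketone by proton loss from C8 or by a 1,2-shift, proton loss from the C3 cation before the ester closes on it, and ionisation of the doubly allylic ester can then outrun the wanted path. The conformer of the planar-chiral ten-membered ring must also be the one predicted by allylic strain, and the orthoacid must collapse towards the secondary ester.
- Fallback, with a neighbouring group that captures the cation irreversibly: set out from 18 and acylate O-4 with Boc2O/DMAP to the tert-butyl carbonate F1.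
  - Steps 12–16 applied to it would give in turn the epoxide F2, the primary alcohol F3, the aldehyde F4, the macrocyclic carbinol F5 and the enone F6.
  - BF3·OEt2 should then give the cyclic carbonate F7: the more nucleophilic carbonate carbonyl traps the C3 cation, and loss of 2-methylpropene leaves a neutral six-membered carbonate with no choice of acyl position.
  - Silylation of O-1 (Et3SiOTf, 2,6-lutidine) gives the triethylsilyl ether F8. Methanolysis of the carbonate (K2CO3, MeOH, 0 °C) gives the diol F9. Esterification with 21 (DCC, DMAP) reaches only the secondary allylic hydroxyl and gives the ester F10.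
  - Bu4NF/AcOH removes both silyl groups, and the sequence comes back to the route at 31.

**Step 12.**

- Most likely to go wrong: the dioxirane also epoxidises the C3=C3a alkene, or facial control by the catalyst is incomplete, because differentiation rests only on electronic deactivation and shielding; the aryl silyl ether may slowly hydrolyse at pH 10.
- Fallback, by hydroxyl direction: set out from 22, remove the PMB group first (DDQ, buffered) to the homoallylic alcohol F11. Epoxidise with catalytic VO(OiPr)3, a chiral bishydroxamic acid ligand (the antipode that gives the (R,R)-epoxide) and cumene hydroperoxide. Only the alkene within reach of the hydroxyl reacts, and the sequence comes back to the route at 24.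

**Step 15.**

- Most likely to go wrong: intermolecular coupling and chromium-induced opening or β-elimination of the epoxy aldehyde compete with closure of a strained ten-membered ring that must hold a ring-trans alkene, a trans-epoxide and a Z-alkene.
- Fallback, closing the ring before the epoxide exists: set out from 22 and pass through the alcohol F11 described above. Dess–Martin oxidation gives the β,γ-unsaturated aldehyde F12. CrCl2/NiCl2 closure gives the macrocyclic trienol F13, and oxidation gives the trienone F14. Shi epoxidation of F14 attacks the only electron-rich unhindered alkene from the outer face of the ring, and the sequence comes back to the route at 28.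

**Step 8.**

- Most likely to go wrong: enantioselectivity is eroded with a small gaseous alkyne and a hindered enal with a cis isopropyl group; addition is slow and methyl transfer from Me2Zn competes.
- Fallback, by reduction instead of addition: set out from 13 and add prop-1-ynylmagnesium bromide to give the racemic carbinol F15. Oxidise with MnO2 to the ynone F16. Reduce with the (R)-methyl-CBS oxazaborolidine and BH3·SMe2; the alkynyl group acts as the small substituent, so the 4R alcohol is expected, and the sequence comes back to the route at 16.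

## Further compounds

F1 | step 17 | (2Z,4R,5Z,8E)-2-iodo-11-[(4-methoxybenzyl)oxy]-9-methyl-6-(propan-2-yl)undeca-2,5,8-trien-4-yl tert-butyl carbonate | C/C(I)=C/[C@H](OC(=O)OC(C)(C)C)/C=C(\C(C)C)C/C=C(\C)CCOCc1ccc(OC)cc1
F2 | step 17 | tert-butyl (2Z,4R,5Z)-2-iodo-7-[(2R,3R)-3-{2-[(4-methoxybenzyl)oxy]ethyl}-3-methyloxiran-2-yl]-6-(propan-2-yl)hepta-2,5-dien-4-yl carbonate | C/C(I)=C/[C@H](OC(=O)OC(C)(C)C)/C=C(\C(C)C)C[C@H]1O[C@]1(C)CCOCc2ccc(OC)cc2
F3 | step 17 | tert-butyl (2Z,4R,5Z)-7-[(2R,3R)-3-(2-hydroxyethyl)-3-methyloxiran-2-yl]-2-iodo-6-(propan-2-yl)hepta-2,5-dien-4-yl carbonate | C/C(I)=C/[C@H](OC(=O)OC(C)(C)C)/C=C(\C(C)C)C[C@H]1O[C@]1(C)CCO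
F4 | step 17 | tert-butyl (2Z,4R,5Z)-2-iodo-7-[(2R,3R)-3-methyl-3-(2-oxoethyl)oxiran-2-yl]-6-(propan-2-yl)hepta-2,5-dien-4-yl carbonate | C/C(I)=C/[C@H](OC(=O)OC(C)(C)C)/C=C(\C(C)C)C[C@H]1O[C@]1(C)CC=O
F5 | step 17 | tert-butyl (1R,3Z,5R,6Z,10R)-8-hydroxy-7,10-dimethyl-3-(propan-2-yl)-11-oxabicyclo[8.1.0]undeca-3,6-dien-5-yl carbonate (both C-8 epimers) | C/C1=C/[C@H](OC(=O)OC(C)(C)C)/C=C(\C(C)C)C[C@H]2O[C@]2(C)CC1O
F6 | step 17 | tert-butyl (1R,3Z,5R,6Z,10R)-7,10-dimethyl-8-oxo-3-(propan-2-yl)-11-oxabicyclo[8.1.0]undeca-3,6-dien-5-yl carbonate | C/C1=C/[C@H](OC(=O)OC(C)(C)C)/C=C(\C(C)C)C[C@H]2O[C@]2(C)CC1=O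
F7 | step 17 | cyclic carbonate of the hydroazulenone bridging O-4 and O-3, with free 1-OH | CC1=C[C@H](O3)[C@@H]2[C@@](C)(CC1=O)[C@H](O)C[C@@]2(OC3=O)C(C)C
F8 | step 17 | cyclic carbonate of the hydroazulenone bridging O-4 and O-3, 1-O-triethylsilyl ether | CC1=C[C@H](O3)[C@@H]2[C@@](C)(CC1=O)[C@H](O[Si](CC)(CC)CC)C[C@@]2(OC3=O)C(C)C
F9 | step 17 | 3,4-dihydroxy-6,8a-dimethyl-3-(propan-2-yl)-1-[(triethylsilyl)oxy]-2,3,3a,4,8,8a-hexahydroazulen-7(1H)-one, configured as in 30 | CC1=C[C@H](O)[C@@H]2[C@@](C)(CC1=O)[C@H](O[Si](CC)(CC)CC)C[C@@]2(O)C(C)C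
F10 | step 17 | 1-O-triethylsilyl ether of 30 | CC1=C[C@H](OC(=O)c3ccc(O[Si](C(C)C)(C(C)C)C(C)C)cc3)[C@@H]2[C@@](C)(CC1=O)[C@H](O[Si](CC)(CC)CC)C[C@@]2(O)C(C)C
F11 | step 12 | (2Z,4R,5Z,8E)-11-hydroxy-2-iodo-9-methyl-6-(propan-2-yl)undeca-2,5,8-trien-4-yl 4-{[tri(propan-2-yl)silyl]oxy}benzoate | C/C(I)=C/[C@H](OC(=O)c1ccc(O[Si](C(C)C)(C(C)C)C(C)C)cc1)/C=C(\C(C)C)C/C=C(\C)CCO
F12 | step 15 | (2Z,4R,5Z,8E)-2-iodo-9-methyl-11-oxo-6-(propan-2-yl)undeca-2,5,8-trien-4-yl 4-{[tri(propan-2-yl)silyl]oxy}benzoate | C/C(I)=C/[C@H](OC(=O)c1ccc(O[Si](C(C)C)(C(C)C)C(C)C)cc1)/C=C(\C(C)C)C/C=C(\C)CC=O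
F13 | step 15 | ten-membered trienol: 27 with the E-alkene in place of the epoxide (both carbinol epimers) | C/C1=C/[C@H](OC(=O)c2ccc(O[Si](C(C)C)(C(C)C)C(C)C)cc2)/C=C(\C(C)C)C/C=C(\C)CC1O
F14 | step 15 | ten-membered trienone: 28 with the E-alkene in place of the epoxide | C/C1=C/[C@H](OC(=O)c2ccc(O[Si](C(C)C)(C(C)C)C(C)C)cc2)/C=C(\C(C)C)C/C=C(\C)CC1=O
F15 | step 8 | racemic (5Z,8E)-11-[(4-methoxybenzyl)oxy]-9-methyl-6-(propan-2-yl)undeca-5,8-dien-2-yn-4-ol | CC#CC(O)/C=C(\C(C)C)C/C=C(\C)CCOCc1ccc(OC)cc1
F16 | step 8 | (5Z,8E)-11-[(4-methoxybenzyl)oxy]-9-methyl-6-(propan-2-yl)undeca-5,8-dien-2-yn-4-one | CC#CC(=O)/C=C(\C(C)C)C/C=C(\C)CCOCc1ccc(OC)cc1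
A1 | alternative 1 | ring B cyclopentanone: methyl 2-(2-tert-butoxy-2-oxoethyl)-2-methyl-3-oxo-5-(propan-2-yl)-5-[(triethylsilyl)oxy]cyclopentane-1-carboxylate, configured as in the SMILES | COC(=O)[C@@H]1[C@@](C)(CC(=O)OC(C)(C)C)C(=O)C[C@@]1(O[Si](CC)(CC)CC)C(C)C
A2 | alternative 1 | open-chain diazoketone: tert-butyl 5-diazo-3-{1-methoxy-4-methyl-1-oxo-3-[(triethylsilyl)oxy]pentan-2-yl}-3-methyl-4-oxopentanoate, configured as in the SMILES | COC(=O)[C@@H]([C@H](O[Si](CC)(CC)CC)C(C)C)[C@@](C)(CC(=O)OC(C)(C)C)C(=O)C=[N+]=[N-]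
A3 | alternative 2 | cyclopentane-fused β-lactone: 6-oxabicyclo[3.2.0]heptan-7-one with 5-isopropyl, 3-(tert-butyldimethylsilyloxy), 2-methyl and 2-{[2-((Z)-1-iodoprop-1-en-2-yl)-1,3-dioxolan-2-yl]methyl} groups | O=C1O[C@@]2(C(C)C)C[C@@H](O[Si](C)(C)C(C)(C)C)[C@](C)(CC3(OCCO3)/C(C)=C\I)[C@@H]12
A4 | alternative 2 | keto acid: 4-[(tert-butyldimethylsilyl)oxy]-3-{[2-((Z)-1-iodoprop-1-en-2-yl)-1,3-dioxolan-2-yl]methyl}-3,7-dimethyl-6-oxooctanoic acid, configured as in the SMILES | OC(=O)C[C@@](C)(CC1(OCCO1)/C(C)=C\I)[C@H](O[Si](C)(C)C(C)(C)C)CC(=O)C(C)C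
A5 | alternative 3 | bicyclic methoxy trienone: 3-[(tert-butyldimethylsilyl)oxy]-5-methoxy-6-methyl-2,3-dihydroazulen-1(8aH)-one, configured as in the SMILES | COC1=C(C)C=C[C@H]2C(=O)C[C@@H](O[Si](C)(C)C(C)(C)C)C2=C1
A6 | alternative 3 | aryl diazoketone: 4-[(tert-butyldimethylsilyl)oxy]-1-diazo-4-(3-methoxy-4-methylphenyl)butan-2-one, configured as in the SMILES | COc1cc(ccc1C)[C@H](O[Si](C)(C)C(C)(C)C)CC(=O)C=[N+]=[N-]
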